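**Plan**

1. Locants: C1 (quaternary, geranyl), C2–C5 (ring A: CH2, =CH, =C(CH3), CH), C6 (CH2), C7 (CH), C8 (CMe2–O), C9 (C=O), C10 (enol-ether carbon), C11 (prenyl-bearing carbon), C12 and C13 (carbinols). Ring A = C1-C2-C3-C4-C5-C13, ring B = C5-C6-C7-C12-C13, ring C = C7-C8-O-C10-C12, ring D = C1-C9-C11-C10-C12-C13.
2. Retrosynthetic cuts: C1–geranyl; C11–C10 (ring D, Claisen acylation by a lactone carbonyl that then becomes the enol ether); C4–CH3; C2–C3 (ring A, intramolecular Michael addition); C5–C13 (ring B, aldol); C1–C9; C12–C13 and C12–OH.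
3. Forward order: ring C first as a γ-lactone from (S)-α-terpineol, whose ten carbons become C3, C4, C5, C6, C7, C8 with its two methyls, C12 and C10; then ring B, ring A, ring D, and the geranyl group last.
4. Enabling feature: C4, the methyl-bearing sp2 carbon of ring A, lies between C3 and C5. Written as a methyl ketone it makes C5 and then C3 nucleophilic, and they meet the two electrophilic carbons of a C13(=O)–C1(=C2H2) unit; C1 is α to the ring D ketone C9, so C2 can be the β-carbon of an exocyclic enone.
5. Stereochemistry: C7 is bought with terpineol; C12 comes from hydroxylation anti to the C7 side chain; C13 from a chelate-controlled aldol; C5 from equilibration during the cis-selective closure of ring A; C1 from alkylation on the convex face.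

Key step: step 7

Remark: (S)-α-terpineol (also reachable from (S)-limonene), 2-bromoacrolein, 5-methylhex-4-enal and geranyl bromide are treated as purchasable.

**Route**

Step 1
Reactants: 1 (S)-α-terpineol
Product: 3 keto lactone (S)-5,5-dimethyl-4-(3-oxobutyl)dihydrofuran-2(3H)-one, via hydroxy keto acid 2 (not isolated)
Conditions: O3, CH2Cl2, −78 °C; then 30% H2O2, HCO2H, 0 → 40 °C
Reagents that add atoms: ozone O=[O+][O-]
Why: Ozonolysis of the trisubstituted ring alkene with oxidative work-up gives the methyl ketone and the carboxylic acid of 2 (formally an isomer of the ozonide), and the tertiary γ-hydroxy acid lactonises under the acidic work-up, so all ten carbons and the stereocentre of terpineol (future C7) are kept.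

Step 2
Reactants: 3 keto lactone; 4 2-bromoacrolein
Product: 7 aldol adduct 3-(2-bromo-1-hydroxyprop-2-enyl)-5,5-dimethyl-4-(3-oxobutyl)dihydrofuran-2(3H)-one (3,4-trans; carbinol epimers), via enol silane 5 (not isolated), via silylated aldol adduct 6 (not isolated)
Conditions: LiN(iPr)2 (1.05 equiv), THF, −78 °C, then Me3SiCl (1.0 equiv); LiN(iPr)2 (1.1 equiv), −78 °C; 4 (1.2 equiv), −78 °C; 0.5 M HCl, 0 °C
Reagents that add atoms: none
Why: The kinetic enolate of the methyl ketone is parked as enol silane 5 so that the second equivalent of base can form only the lactone enolate, which undergoes aldol addition (1,2) to the aldehyde carbon of 4 anti to the C7 side chain; both new centres are erased in step 3 and the acidic work-up returns the ketone.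

Step 3
Reactants: 7 aldol adduct
Product: 9 hydroxy keto lactone 3-(2-bromoacryloyl)-3-hydroxy-5,5-dimethyl-4-(3-oxobutyl)dihydrofuran-2(3H)-one (3-OH trans to the 4-side chain), via β-keto lactone 8 (not isolated)
Conditions: Dess–Martin periodinane, CH2Cl2, 0 °C; then dimethyldioxirane (acetone solution), −20 → 0 °C
Reagents that add atoms: dimethyldioxirane CC1(C)OO1
Why: Dess–Martin oxidation of the allylic alcohol gives β-keto lactone 8, whose enol is oxidised in the same flask by the dioxirane (Rubottom-type α-hydroxylation of a β-dicarbonyl compound) on the face opposite to the C7 side chain, which sets C12 with the hydroxyl trans and the acyl group cis to that chain.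

Step 4
Reactants: 9 hydroxy keto lactone
Product: 10 bicyclic diol 5-acetyl-6-(1-bromoethenyl)-6,6a-dihydroxy-3,3-dimethylhexahydro-1H-cyclopenta[c]furan-1-one (6-OH cis to 6a-OH; acetyl drawn cis to 6-OH)
Conditions: LiN(SiMe3)2 (2.2 equiv), THF (0.02 M), −78 → −40 °C; AcOH at −40 °C
Reagents that add atoms: none
Why: Intramolecular aldol addition (5-enolexo-exo-trig) of the more substituted enolate of the methyl ketone, reached by proton exchange, to the C13 ketone closes ring B, with lithium bridging the C12 alkoxide and the C13 carbonyl oxygen (chelate control) so that the new C13 hydroxyl is cis to the C12 hydroxyl; the C5 configuration formed here is provisional and is settled in step 7.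

Step 5
Reactants: 10 bicyclic diol; 11 5-methylhex-4-enal
Product: 12 allylic alcohol 5-acetyl-6,6a-dihydroxy-6-(3-hydroxy-7-methylocta-1,6-dien-2-yl)-3,3-dimethylhexahydro-1H-cyclopenta[c]furan-1-one (C9 epimers)
Conditions: CrCl2 (6 equiv), NiCl2 (2 mol %), 11 (2 equiv), DMF, 23 °C
Reagents that add atoms: none
Why: Nozaki–Hiyama–Kishi coupling of the 1-bromovinyl group with the aldehyde is selective for the aldehyde over the ketone and the lactone and tolerates the free tertiary alcohols; the new carbinol centre C9 is a mixture that is oxidised in step 6.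

Step 6
Reactants: 12 allylic alcohol
Product: 13 enone 5-acetyl-6,6a-dihydroxy-3,3-dimethyl-6-(7-methyl-3-oxoocta-1,6-dien-2-yl)hexahydro-1H-cyclopenta[c]furan-1-one
Conditions: Dess–Martin periodinane, CH2Cl2, 0 → 23 °C
Reagents that add atoms: none
Why: Dess–Martin oxidation of the secondary allylic alcohol (the tertiary alcohols are inert) gives the exocyclic α-methylene ketone in which C2 is the electrophilic β-carbon.

Step 7
Reactants: 13 enone
Product: 16 tricyclic silyl enol ether (ring A cyclohexanone cis-fused to ring B; C1=C9 trimethylsilyl enol ether; 12-OSiMe3 and 13-OSiMe3), via C5 epimer 14 (not isolated), via trilithium enolate 15 (not isolated)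
Conditions: LiN(SiMe3)2 (3.3 equiv), THF (0.01 M), −78 → −30 °C; then Me3SiCl (6 equiv), Et3N, −78 → 23 °C
Reagents that add atoms: chlorotrimethylsilane C[Si](C)(C)Cl
Why: LiN(SiMe3)2 deprotonates both tertiary hydroxyls and, reversibly, the methyl ketone, so C5 epimerises through its enolate while the C3 (methyl) enolate adds to the unsubstituted β-carbon C2 of the exocyclic α-methylene ketone, and the resulting C1=C9 enolate and the two alkoxides are fixed as silyl derivatives. The closest known reaction type is the base-mediated intramolecular Michael addition of a ketone enolate to an enone with O-silyl trapping of the product enolate. Ring A closes in the 6-(enolendo)-endo-trig mode, the polarisation of the enone directing C3 to C2 and not to C1 (5-exo). C1 and C2 gain no lasting stereocentre here; C5 is the centre that is settled, because epimer 14, with the acetyl group cis to the C13 side arm, should close the cis-fused bicyclo[4.3.0] ring through a nearly planar transition state much faster than 13 could close a trans-fused one, and it is drained from the equilibrium (Curtin–Hammett). The step needs C3, not C5 or C11, to attack C2, and needs C9 to stay distinguishable from the new C4 ketone: C5 could only form a four-membered ring, the C11 dienolate has no small-ring outlet at low temperature, and the silyl trap keeps C9 masked and regiodefined for steps 8 to 10.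

Step 8
Reactants: 16 tricyclic silyl enol ether
Product: 17 enol triflate (C3=C4 alkene with the triflate on C4; silyl groups as in 16)
Conditions: KN(SiMe3)2 (1.2 equiv), THF, −78 °C; PhNTf2 (1.3 equiv), −78 → −40 °C; AcOH (1.2 equiv), then pH 7 buffer
Reagents that add atoms: N-phenylbis(trifluoromethanesulfonimide) O=S(=O)(N(c1ccccc1)S(=O)(=O)C(F)(F)F)C(F)(F)F
Why: Kinetic deprotonation of the only ketone occurs at the C3 methylene and not at the hindered ring-fusion C5–H, and O-triflation of the potassium enolate gives the C3=C4 enol triflate while C9 stays masked as its silyl enol ether.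

Step 9
Reactants: 17 enol triflate
Product: 19 diol ketone (rings A, B and C; C3=C4 with the methyl on C4; 1-H; C9 ketone bearing the 4-methylpent-3-enyl chain; free 12-OH and 13-OH), via methylated enol silane 18 (not isolated)
Conditions: Pd(PPh3)4 (5 mol %), MeZnCl (3 equiv), THF, 23 °C; then Bu4NF (3.5 equiv), AcOH (4 equiv), 0 °C
Reagents that add atoms: methylzinc chloride C[Zn]Cl
Why: Negishi coupling of the enol triflate with MeZnCl puts the methyl group on C4 with the C3=C4 alkene in place, and buffered fluoride then cleaves the three silyl groups, the enol ether being protonated at C1 on the convex face (C1 stays epimerisable and is set in step 11).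

Step 10
Reactants: 19 diol ketone
Product: 21 tetracycle lacking the geranyl group (the target skeleton with H on C1), via hydroxy diketone 20 (not isolated)
Conditions: LiN(iPr)2 (4.5 equiv), THF, −78 → 0 °C; AcOH (5 equiv); then TsOH·H2O (10 mol %), CH2Cl2, 23 °C
Reagents that add atoms: none
Why: Kinetic deprotonation of the C9 ketone at the C11 methylene and intramolecular Claisen (Dieckmann-type) acylation by the lactone carbonyl C10 closes ring D, the tertiary C8 alkoxide being expelled and the β-diketonate driving the reaction; on acidification the C8 hydroxyl adds back to C10 and loses water to give the enol ether of ring C, the only five-membered cyclodehydration open now that C13 is a carbinol.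

Step 11
Reactants: 21 tetracycle; 22 geranyl bromide
Product: 23 CNP0323114.1 (target)
Conditions: LiN(iPr)2 (3.3 equiv), THF/DMPU (5:1), −78 °C; 22 (1.5 equiv), −78 → −30 °C; AcOH at −78 °C
Reagents that add atoms: none
Why: Excess lithium amide gives the dialkoxide and then the α′ enolate of the vinylogous ester at C1 (kinetic Stork–Danheiser-type deprotonation, run on the lithium alkoxides as in a Fráter–Seebach alkylation so that β-elimination of the C13 oxygen is impossible), and geranyl bromide alkylates C1 on the convex face of the bowl-shaped tetracycle, cis to the C13 hydroxyl, which sets the last stereocentre.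

**Compound list**

1 | (S)-α-terpineol | CC1=CC[C@H](CC1)C(C)(C)O | starting material
2 | (S)-3-(2-hydroxypropan-2-yl)-6-oxoheptanoic acid | CC(=O)CC[C@@H](CC(O)=O)C(C)(C)O | intermediate
3 | (S)-5,5-dimethyl-4-(3-oxobutyl)dihydrofuran-2(3H)-one | CC(=O)CC[C@@H]1C(C)(C)OC(=O)C1 | intermediate
4 | 2-bromoacrolein (2-bromoprop-2-enal) | C=C(Br)C=O | starting material
5 | (S)-5,5-dimethyl-4-[3-(trimethylsilyloxy)but-3-enyl]dihydrofuran-2(3H)-one | C=C(O[Si](C)(C)C)CC[C@@H]1C(C)(C)OC(=O)C1 | intermediate
6 | 3,4-trans-3-(2-bromo-1-hydroxyprop-2-enyl)-5,5-dimethyl-4-[3-(trimethylsilyloxy)but-3-enyl]dihydrofuran-2(3H)-one (carbinol epimers; lithium alkoxide in the flask) | C=C(O[Si](C)(C)C)CC[C@@H]1C(C)(C)OC(=O)[C@H]1C(O)C(Br)=C | intermediate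
7 | 3,4-trans-3-(2-bromo-1-hydroxyprop-2-enyl)-5,5-dimethyl-4-(3-oxobutyl)dihydrofuran-2(3H)-one (carbinol epimers) | CC(=O)CC[C@@H]1C(C)(C)OC(=O)[C@H]1C(O)C(Br)=C | intermediate
8 | 3-(2-bromoacryloyl)-5,5-dimethyl-4-(3-oxobutyl)dihydrofuran-2(3H)-one (C3 enolisable) | CC(=O)CC[C@@H]1C(C)(C)OC(=O)C1C(=O)C(Br)=C | intermediate
9 | 3-(2-bromoacryloyl)-3-hydroxy-5,5-dimethyl-4-(3-oxobutyl)dihydrofuran-2(3H)-one, 3-OH trans to the 4-side chain | CC(=O)CC[C@@H]1C(C)(C)OC(=O)[C@]1(O)C(=O)C(Br)=C | intermediate
10 | 5-acetyl-6-(1-bromoethenyl)-6,6a-dihydroxy-3,3-dimethylhexahydro-1H-cyclopenta[c]furan-1-one; 6-OH, 6a-OH and H-3a on one face, acetyl drawn cis to 6-OH | CC(=O)[C@H]1C[C@@H]2C(C)(C)OC(=O)[C@]2(O)[C@]1(O)C(Br)=C | intermediate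
11 | 5-methylhex-4-enal | CC(C)=CCCC=O | starting material
12 | 5-acetyl-6,6a-dihydroxy-6-(3-hydroxy-7-methylocta-1,6-dien-2-yl)-3,3-dimethylhexahydro-1H-cyclopenta[c]furan-1-one (C9 epimers) | CC(=O)[C@H]1C[C@@H]2C(C)(C)OC(=O)[C@]2(O)[C@]1(O)C(=C)C(O)CCC=C(C)C | intermediate
13 | 5-acetyl-6,6a-dihydroxy-3,3-dimethyl-6-(7-methyl-3-oxoocta-1,6-dien-2-yl)hexahydro-1H-cyclopenta[c]furan-1-one | CC(=O)[C@H]1C[C@@H]2C(C)(C)OC(=O)[C@]2(O)[C@]1(O)C(=C)C(=O)CCC=C(C)C | intermediate
14 | C5 epimer of 13 (acetyl trans to 6-OH, cis to the C13 side arm) | CC(=O)[C@@H]1C[C@@H]2C(C)(C)OC(=O)[C@]2(O)[C@]1(O)C(=C)C(=O)CCC=C(C)C | intermediate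
15 | trilithium salt of the Michael adduct (C1=C9 enolate, 12- and 13-alkoxides) | [Li+].[Li+].[Li+].CC(C)=CCC/C([O-])=C1\CCC(=O)[C@@H]2C[C@@H]3C(C)(C)OC(=O)[C@]3([O-])[C@@]21[O-] | intermediate
16 | tricyclic C4 ketone with C1=C9 trimethylsilyl enol ether and 12,13-bis(trimethylsilyl) ethers; rings A and B cis-fused | CC(C)=CCC/C(O[Si](C)(C)C)=C1\CCC(=O)[C@@H]2C[C@@H]3C(C)(C)OC(=O)[C@]3(O[Si](C)(C)C)[C@@]21O[Si](C)(C)C | intermediate
17 | C3=C4 enol triflate of 16 | CC(C)=CCC/C(O[Si](C)(C)C)=C1\CC=C(OS(=O)(=O)C(F)(F)F)[C@@H]2C[C@@H]3C(C)(C)OC(=O)[C@]3(O[Si](C)(C)C)[C@@]21O[Si](C)(C)C | intermediate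
18 | 4-methyl analogue of 17 (tris-silylated) | CC(C)=CCC/C(O[Si](C)(C)C)=C1\CC=C(C)[C@@H]2C[C@@H]3C(C)(C)OC(=O)[C@]3(O[Si](C)(C)C)[C@@]21O[Si](C)(C)C | intermediate
19 | tricyclic diol ketone: rings A, B, C; 1-H on the convex face; C9 ketone with 4-methylpent-3-enyl chain | CC(C)=CCCC(=O)[C@@H]1CC=C(C)[C@@H]2C[C@@H]3C(C)(C)OC(=O)[C@]3(O)[C@@]21O | intermediate
20 | ring-opened hydroxy diketone: rings A, B, D; C9 and C10 ketones; C8 tertiary alcohol (C11 enolisable) | CC(C)=CCC1C(=O)[C@@H]2CC=C(C)[C@@H]3C[C@H](C(C)(C)O)[C@](O)(C1=O)[C@@]32O | intermediate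
21 | tetracycle with H in place of geranyl on C1 | [C@H]12CC=C(C)[C@@H]3C[C@@H]4C(C)(C)OC(=C(CC=C(C)C)C1=O)[C@]4(O)[C@@]32O | intermediate
22 | geranyl bromide | CC(C)=CCC/C(C)=C/CBr | starting material
23 | CNP0323114.1 | CC(C)=CCC/C(C)=C/C[C@]12CC=C(C)[C@@H]3C[C@@H]4C(C)(C)OC(=C(CC=C(C)C)C1=O)[C@]4(O)[C@@]32O | target

**Count and risks**

Total step count: 11. Longest linear sequence: 11 steps (1 to 23).

Step 7. The ring closure may fail through slow equilibration at C5 relative to unproductive proton transfer, through retro-aldol opening of ring B at the C13 alkoxide, or through oligomerisation of the enone. The fallback replaces the polar closure by a radical one; it leaves the route at 12 and returns at 19, bypassing steps 6 to 9. The methyl ketone of 12 would be iodomethylenated by a Stork–Zhao-type olefination ((iodomethyl)triphenylphosphonium iodide, NaN(SiMe3)2, THF, −78 → 0 °C). The basic ylide also equilibrates C5, and the epimer with the new alkenyl group cis to the C13 side arm would be separated as vinyl iodide F1. Dess–Martin oxidation would give α-methylene ketone F2. Bu3SnH with AIBN (benzene, 80 °C, high dilution) would then generate the C3 vinyl radical, which closes ring A by 6-endo-trig addition to C2; the E/Z mixture of the iodide is immaterial because the vinyl radical inverts. Reduction of the α-keto radical at C1 gives 19.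

Step 4. The aldol may suffer from poor facial selectivity at C13 if the lithium chelate is not maintained, from competing Claisen attack of the C5 enolate on the lactone carbonyl, or from base-induced destruction of the bromoenone. The fallback changes the order so that the aldol runs under neutral enamine catalysis; it leaves at 9 and returns at 12. Nozaki–Hiyama–Kishi coupling of 9 with 11 (CrCl2, NiCl2 cat., DMF, 23 °C) would first give hydroxy enone F3, which no longer carries the base-sensitive bromoenone. Pyrrolidinium acetate (20 mol %, CH2Cl2, 23 °C) would then effect the 5-enolexo aldol cyclisation through the enamine of the methyl ketone, the hydrogen bond from the C12 hydroxyl to the C13 carbonyl directing the face, to give 12.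

Step 11. The alkylation may fail through incomplete deprotonation of the hindered C1–H, O-alkylation of the dienolate, or retro-aldol cleavage of the C1–C13 bond at the alkoxide after alkylation. The fallback replaces enolate alkylation by palladium-catalysed decarboxylative allylation; it leaves at 21 and returns at 23. The dienolate of 21 would be O-acylated with geranyl chloroformate (LiN(iPr)2, THF, −78 °C; the hindered tertiary alkoxides are expected to stay unacylated) to give enol carbonate F4. Pd(PPh3)4 (5 mol %, THF, 23 °C) would ionise F4 to a π-geranyl palladium enolate ion pair that recombines at C1 on the convex face with loss of CO2 (Tsuji allylation); attack at the less substituted allyl terminus gives the linear (E)-geranyl group of 23.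

Further compounds
F1 | step 7 | 5-(1-iodoprop-1-en-2-yl) analogue of 12, alkenyl group cis to the C13 side arm (E/Z and C9 mixtures) | IC=C(C)[C@@H]1C[C@@H]2C(C)(C)OC(=O)[C@]2(O)[C@]1(O)C(=C)C(O)CCC=C(C)C
F2 | step 7 | α-methylene ketone from F1 | IC=C(C)[C@@H]1C[C@@H]2C(C)(C)OC(=O)[C@]2(O)[C@]1(O)C(=C)C(=O)CCC=C(C)C
F3 | step 4 | 3-hydroxy-3-(3-hydroxy-7-methyl-2-methylideneoct-6-enoyl)-5,5-dimethyl-4-(3-oxobutyl)dihydrofuran-2(3H)-one (C9 epimers) | CC(=O)CC[C@@H]1C(C)(C)OC(=O)[C@]1(O)C(=O)C(=C)C(O)CCC=C(C)C
F4 | step 11 | geranyl enol carbonate of 21 (C1=C9 enol) | CC(C)=CCC/C(C)=C/COC(=O)OC1=C2CC=C(C)[C@@H]3C[C@@H]4C(C)(C)OC(=C1CC=C(C)C)[C@]4(O)[C@@]32O
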